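## Retrosynthetic overview

1. Last: the trans C5–Cl/C4–Br pair of ring A from the C4=C5 cyclohexene (epoxide, tertiary bromide, bromonium, chloride), then removal of the C3' protecting group.
2. Ring B (bromo-oxane): 6-endo bromoetherification of the C2' tertiary alcohol onto the prenyl alkene, which sets C5'.
3. Fragment union at C2'–C3': chelation-controlled addition of an enantioenriched α-alkoxy organometallic (C3'–C6' fragment, made from an acylstannane) to the ring A methyl ketone.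
4. Ring A: ring-closing metathesis of the 1,7-diene from an Evans syn-aldol, which sets C1 and C2.
5. Order of ring formation: ring A by metathesis first, ring B by bromoetherification second.

Assumption (locants): ring A is the cyclohexane with C1 = CH–OAc, C2 = CH bearing the oxane, C4 = CHBr, C5 = C(Cl)CH3; ring B is the oxane with C2' quaternary, C3' = CHOH, C5' = CHBr, C6' = CMe2.

## Route

Step 1
Reactants: 1 3-methylbut-3-en-1-ol
Product: 2 3-methylbut-3-enal
Conditions: Dess–Martin periodinane, NaHCO3, CH2Cl2, 0 °C; cold solution used directly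
Reagents that add atoms: none
Why: Dess–Martin oxidation under buffered, non-aqueous conditions gives the β,γ-unsaturated aldehyde without isomerisation to the conjugated enal.

Step 2
Reactants: 3 (S)-4-benzyloxazolidin-2-one; 4 pent-4-enoyl chloride
Product: 5 (S)-4-benzyl-3-(pent-4-enoyl)oxazolidin-2-one
Conditions: n-BuLi, THF, −78 °C; then 4, −78 → 0 °C
Reagents that add atoms: none
Why: N-acylation of the lithiated Evans auxiliary is a standard, high-yielding acyl substitution that creates no new stereocentre.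

Step 3
Reactants: 5 (S)-4-benzyl-3-(pent-4-enoyl)oxazolidin-2-one; 2 3-methylbut-3-enal
Product: 7 (4S)-4-benzyl-3-[(2S,3R)-3-hydroxy-5-methyl-2-(prop-2-en-1-yl)hex-5-enoyl]oxazolidin-2-one, via dibutylboron Z-enolate 6 (not isolated)
Conditions: Bu2BOTf, iPr2NEt, CH2Cl2, −78 → 0 °C; then 2, −78 → 0 °C; pH 7 buffer, MeOH, H2O2
Reagents that add atoms: none
Why: Evans syn-aldol reaction, in which the Z-boron enolate reacts through a Zimmerman–Traxler chair on the face away from the benzyl group, setting C2 (S) and C1 (R) of ring A in a syn relationship.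

Step 4
Reactants: 7 (4S)-4-benzyl-3-[(2S,3R)-3-hydroxy-5-methyl-2-(prop-2-en-1-yl)hex-5-enoyl]oxazolidin-2-one
Product: 8 (2S,3R)-3-hydroxy-N-methoxy-N,5-dimethyl-2-(prop-2-en-1-yl)hex-5-enamide
Conditions: MeNH(OMe)·HCl, AlMe3, CH2Cl2, −10 → 0 °C
Reagents that add atoms: N,O-dimethylhydroxylamine hydrochloride, CNOC.Cl
Why: Weinreb transamidation by the aluminium amide, assisted by the free β-hydroxy group, removes the auxiliary without touching either stereocentre.

Step 5
Reactants: 8 (2S,3R)-3-hydroxy-N-methoxy-N,5-dimethyl-2-(prop-2-en-1-yl)hex-5-enamide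
Product: 9 (1S,6R)-6-hydroxy-N-methoxy-N,4-dimethylcyclohex-3-ene-1-carboxamide
Conditions: second-generation Grubbs catalyst (3 mol %), CH2Cl2, 40 °C
Reagents that add atoms: none
Why: Ring-closing metathesis of the vinyl and 2-methylallyl termini of the 1,7-diene closes ring A as the trisubstituted cyclohexene with loss of ethene and no change at the stereocentres.

Step 6
Reactants: 9 (1S,6R)-6-hydroxy-N-methoxy-N,4-dimethylcyclohex-3-ene-1-carboxamide
Product: 10 1-[(1S,6R)-6-hydroxy-4-methylcyclohex-3-en-1-yl]ethan-1-one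
Conditions: MeMgBr (3 equiv), THF, 0 °C; cold aqueous work-up
Reagents that add atoms: methylmagnesium bromide, C[Mg]Br
Why: Weinreb ketone synthesis, in which the stable magnesium chelate prevents over-addition and frees the cis β-hydroxy ketone only on quenching, so C2 is not epimerised.

Step 7
Reactants: 11 4-methylpent-3-en-1-ol
Product: 12 4-methylpent-3-enal
Conditions: Dess–Martin periodinane, NaHCO3, CH2Cl2, 0 °C; used at once
Reagents that add atoms: none
Why: Buffered Dess–Martin oxidation gives the skipped enal without migration of the double bond.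

Step 8
Reactants: 12 4-methylpent-3-enal
Product: 13 rac-4-methyl-1-(tributylstannyl)pent-3-en-1-ol
Conditions: Bu3SnH, LiN(iPr)2, THF, 0 °C; then 12, −78 °C; H2O; used crude
Reagents that add atoms: tributylstannyllithium, [Li][Sn](CCCC)(CCCC)CCCC
Why: 1,2-addition of the stannyl anion to the aldehyde gives the α-hydroxystannane as a racemate, which is corrected in step 10.

Step 9
Reactants: 13 rac-4-methyl-1-(tributylstannyl)pent-3-en-1-ol
Product: 14 4-methyl-1-(tributylstannyl)pent-3-en-1-one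
Conditions: EtMgBr, THF, 0 °C; then 1,1'-(azodicarbonyl)dipiperidine, 0 °C → rt
Reagents that add atoms: none
Why: Mukaiyama-type oxidation of the magnesium alkoxide by hydride transfer to the azo compound gives the acylstannane under non-acidic conditions that avoid destannylation.

Step 10
Reactants: 14 4-methyl-1-(tributylstannyl)pent-3-en-1-one
Product: 15 (1R)-4-methyl-1-(tributylstannyl)pent-3-en-1-ol
Conditions: (S)-BINAL-H, LiAlH(OEt)[(S)-1,1'-binaphthalene-2,2'-diolate], THF, −78 °C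
Reagents that add atoms: none
Why: BINAL-H asymmetric reduction, in which the stannyl group takes the place of the unsaturated substituent in the chair transition state, so the (S)-reagent delivers hydride to give the (1R)-carbinol that becomes C3'.

Step 11
Reactants: 15 (1R)-4-methyl-1-(tributylstannyl)pent-3-en-1-ol
Product: 16 tributyl[(1R)-1-(methoxymethoxy)-4-methylpent-3-en-1-yl]stannane
Conditions: MOMCl, iPr2NEt, CH2Cl2, 0 °C
Reagents that add atoms: chloromethyl methyl ether, COCCl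
Why: O-alkylation (acetal formation) under mild base protects the labile α-hydroxystannane without touching the carbinol centre.

Step 12
Reactants: 16 tributyl[(1R)-1-(methoxymethoxy)-4-methylpent-3-en-1-yl]stannane; 10 1-[(1S,6R)-6-hydroxy-4-methylcyclohex-3-en-1-yl]ethan-1-one
Product: 19 (1R,6S)-6-[(2S,3S)-2-hydroxy-3-(methoxymethoxy)-6-methylhept-5-en-2-yl]-3-methylcyclohex-3-en-1-ol, via organolithium 17 (not isolated), via organomagnesium bromide 18 (not isolated)
Conditions: 16 (2.2 equiv), n-BuLi, THF, −78 °C; MgBr2·OEt2, −78 °C; then 10, −78 → −40 °C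
Reagents that add atoms: none
Why: Tin–lithium exchange and transmetalation to magnesium go with retention, and the α-alkoxy Grignard reagent adds to the six-membered magnesium chelate of the β-alkoxido ketone on its convex face (chelation-controlled 1,2-addition), setting C2' (S) while C3' (S) comes from the reagent.

Step 13
Reactants: 19 (1R,6S)-6-[(2S,3S)-2-hydroxy-3-(methoxymethoxy)-6-methylhept-5-en-2-yl]-3-methylcyclohex-3-en-1-ol
Product: 20 (1R,6S)-6-[(2S,3S)-2-hydroxy-3-(methoxymethoxy)-6-methylhept-5-en-2-yl]-3-methylcyclohex-3-en-1-yl acetate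
Conditions: Ac2O, DMAP, pyridine, CH2Cl2, 0 °C → rt
Reagents that add atoms: acetic anhydride, CC(=O)OC(C)=O
Why: Chemoselective acylation, in which the secondary C1 hydroxy group is esterified and the tertiary C2' hydroxy group is left free for the cyclisation.

Step 14
Reactants: 20 (1R,6S)-6-[(2S,3S)-2-hydroxy-3-(methoxymethoxy)-6-methylhept-5-en-2-yl]-3-methylcyclohex-3-en-1-yl acetate
Product: 21 (1R,6S)-6-[(2S,3S,5S)-5-bromo-3-(methoxymethoxy)-2,6,6-trimethyloxan-2-yl]-3-methylcyclohex-3-en-1-yl acetate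
Conditions: 2,4,4,6-tetrabromocyclohexa-2,5-dien-1-one (TBCO), CH2Cl2, −20 → 0 °C, dark
Reagents that add atoms: 2,4,4,6-tetrabromocyclohexa-2,5-dien-1-one, O=C1C(Br)=CC(Br)(Br)C=C1Br
Why: 6-endo bromoetherification (Markovnikov, anti addition) through a chair with the cyclohexenyl group equatorial closes ring B and places bromine equatorial, setting C5' (S).

Step 15
Reactants: 21 (1R,6S)-6-[(2S,3S,5S)-5-bromo-3-(methoxymethoxy)-2,6,6-trimethyloxan-2-yl]-3-methylcyclohex-3-en-1-yl acetate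
Product: 22 (1R,2S,4S,5R)-2-[(2S,3S,5S)-5-bromo-3-(methoxymethoxy)-2,6,6-trimethyloxan-2-yl]-4,5-epoxy-5-methylcyclohexyl acetate
Conditions: mCPBA, NaHCO3, CH2Cl2, 0 °C
Reagents that add atoms: 3-chloroperoxybenzoic acid, OOC(=O)c1cccc(Cl)c1
Why: Prilezhaev epoxidation takes place on the ring face opposite the pseudoaxial acetoxy group and the oxanyl group, giving the epoxide trans to both.

Step 16
Reactants: 22 (1R,2S,4S,5R)-2-[(2S,3S,5S)-5-bromo-3-(methoxymethoxy)-2,6,6-trimethyloxan-2-yl]-4,5-epoxy-5-methylcyclohexyl acetate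
Product: 23 (1R,2S,4S,5S)-5-bromo-2-[(2S,3S,5S)-5-bromo-3-(methoxymethoxy)-2,6,6-trimethyloxan-2-yl]-4-hydroxy-5-methylcyclohexyl acetate
Conditions: HBr (48 % aq), CHCl3, −20 °C, 10 min
Reagents that add atoms: hydrogen bromide, Br
Why: Acid-promoted epoxide opening that is both Markovnikov and trans-diaxial (Fürst–Plattner) puts bromide axial on the tertiary C5 with inversion and leaves an axial hydroxy group at C4.

Step 17
Reactants: 23 (1R,2S,4S,5S)-5-bromo-2-[(2S,3S,5S)-5-bromo-3-(methoxymethoxy)-2,6,6-trimethyloxan-2-yl]-4-hydroxy-5-methylcyclohexyl acetate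
Product: 25 (1R,2S,4R,5R)-4-bromo-2-[(2S,3S,5S)-5-bromo-3-(methoxymethoxy)-2,6,6-trimethyloxan-2-yl]-5-chloro-5-methylcyclohexyl acetate, via chlorosulfite 24 (not isolated)
Conditions: SOCl2, pyridine, CH2Cl2, −30 → 0 °C; then toluene, 80 °C
Reagents that add atoms: thionyl chloride, O=S(Cl)Cl
Why: Neighbouring-group participation, in which the anti-periplanar C5 bromine displaces the chlorosulfite to a bromonium ion that chloride opens at the tertiary carbon from the opposite face (1,2-bromine shift, C4 R and C5 R), and warming converts any diaxial regioisomer into the same diequatorial product.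

Step 18
Reactants: 25 (1R,2S,4R,5R)-4-bromo-2-[(2S,3S,5S)-5-bromo-3-(methoxymethoxy)-2,6,6-trimethyloxan-2-yl]-5-chloro-5-methylcyclohexyl acetate
Product: 26 (1R,2S,4R,5R)-4-bromo-2-[(2S,3S,5S)-5-bromo-3-hydroxy-2,6,6-trimethyloxan-2-yl]-5-chloro-5-methylcyclohexyl acetate
Conditions: Me2BBr, CH2Cl2, −78 °C; then aqueous NaHCO3
Reagents that add atoms: none
Why: Lewis-acid cleavage of the methoxymethyl acetal at low temperature frees the C3' hydroxy group without affecting the acetate, the halides or the oxane.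

## Compound list

1 | 3-methylbut-3-en-1-ol | CC(=C)CCO | starting material
2 | 3-methylbut-3-enal | CC(=C)CC=O | intermediate
3 | (S)-4-benzyloxazolidin-2-one | O=C1N[C@@H](Cc2ccccc2)CO1 | starting material
4 | pent-4-enoyl chloride | C=CCCC(Cl)=O | starting material
5 | (S)-4-benzyl-3-(pent-4-enoyl)oxazolidin-2-one | C=CCCC(=O)N1[C@@H](Cc2ccccc2)COC1=O | intermediate
6 | dibutylboron Z-enolate of 5 | C=CC/C=C(\OB(CCCC)CCCC)N1[C@@H](Cc2ccccc2)COC1=O | intermediate
7 | (4S)-4-benzyl-3-[(2S,3R)-3-hydroxy-5-methyl-2-(prop-2-en-1-yl)hex-5-enoyl]oxazolidin-2-one | C=C(C)C[C@@H](O)[C@H](CC=C)C(=O)N1[C@@H](Cc2ccccc2)COC1=O | intermediate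
8 | (2S,3R)-3-hydroxy-N-methoxy-N,5-dimethyl-2-(prop-2-en-1-yl)hex-5-enamide | C=C(C)C[C@@H](O)[C@H](CC=C)C(=O)N(C)OC | intermediate
9 | (1S,6R)-6-hydroxy-N-methoxy-N,4-dimethylcyclohex-3-ene-1-carboxamide | O[C@@H]1CC(C)=CC[C@@H]1C(=O)N(C)OC | intermediate
10 | 1-[(1S,6R)-6-hydroxy-4-methylcyclohex-3-en-1-yl]ethan-1-one | O[C@@H]1CC(C)=CC[C@@H]1C(C)=O | intermediate
11 | 4-methylpent-3-en-1-ol | CC(C)=CCCO | starting material
12 | 4-methylpent-3-enal | CC(C)=CCC=O | intermediate
13 | rac-4-methyl-1-(tributylstannyl)pent-3-en-1-ol | CC(C)=CCC(O)[Sn](CCCC)(CCCC)CCCC | intermediate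
14 | 4-methyl-1-(tributylstannyl)pent-3-en-1-one | CC(C)=CCC(=O)[Sn](CCCC)(CCCC)CCCC | intermediate
15 | (1R)-4-methyl-1-(tributylstannyl)pent-3-en-1-ol | CC(C)=CC[C@H](O)[Sn](CCCC)(CCCC)CCCC | intermediate
16 | tributyl[(1R)-1-(methoxymethoxy)-4-methylpent-3-en-1-yl]stannane | CC(C)=CC[C@H](OCOC)[Sn](CCCC)(CCCC)CCCC | intermediate
17 | [(1R)-1-(methoxymethoxy)-4-methylpent-3-en-1-yl]lithium | CC(C)=CC[C@H](OCOC)[Li] | intermediate
18 | bromo[(1R)-1-(methoxymethoxy)-4-methylpent-3-en-1-yl]magnesium | CC(C)=CC[C@H](OCOC)[Mg]Br | intermediate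
19 | (1R,6S)-6-[(2S,3S)-2-hydroxy-3-(methoxymethoxy)-6-methylhept-5-en-2-yl]-3-methylcyclohex-3-en-1-ol | O[C@@H]1CC(C)=CC[C@@H]1[C@](C)(O)[C@@H](OCOC)CC=C(C)C | intermediate
20 | (1R,6S)-6-[(2S,3S)-2-hydroxy-3-(methoxymethoxy)-6-methylhept-5-en-2-yl]-3-methylcyclohex-3-en-1-yl acetate | CC(=O)O[C@@H]1CC(C)=CC[C@@H]1[C@](C)(O)[C@@H](OCOC)CC=C(C)C | intermediate
21 | (1R,6S)-6-[(2S,3S,5S)-5-bromo-3-(methoxymethoxy)-2,6,6-trimethyloxan-2-yl]-3-methylcyclohex-3-en-1-yl acetate | CC(=O)O[C@@H]1CC(C)=CC[C@@H]1[C@]1(C)OC(C)(C)[C@@H](Br)C[C@@H]1OCOC | intermediate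
22 | (1R,2S,4S,5R)-2-[(2S,3S,5S)-5-bromo-3-(methoxymethoxy)-2,6,6-trimethyloxan-2-yl]-4,5-epoxy-5-methylcyclohexyl acetate (oxirane trans to the acetoxy and oxanyl groups) | CC(=O)O[C@@H]1C[C@@]2(C)O[C@H]2C[C@@H]1[C@]1(C)OC(C)(C)[C@@H](Br)C[C@@H]1OCOC | intermediate
23 | (1R,2S,4S,5S)-5-bromo-2-[(2S,3S,5S)-5-bromo-3-(methoxymethoxy)-2,6,6-trimethyloxan-2-yl]-4-hydroxy-5-methylcyclohexyl acetate | CC(=O)O[C@@H]1C[C@](C)(Br)[C@@H](O)C[C@@H]1[C@]1(C)OC(C)(C)[C@@H](Br)C[C@@H]1OCOC | intermediate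
24 | chlorosulfite of 23 at the C4 oxygen | CC(=O)O[C@@H]1C[C@](C)(Br)[C@@H](OS(Cl)=O)C[C@@H]1[C@]1(C)OC(C)(C)[C@@H](Br)C[C@@H]1OCOC | intermediate
25 | (1R,2S,4R,5R)-4-bromo-2-[(2S,3S,5S)-5-bromo-3-(methoxymethoxy)-2,6,6-trimethyloxan-2-yl]-5-chloro-5-methylcyclohexyl acetate | CC(=O)O[C@@H]1C[C@@](C)(Cl)[C@H](Br)C[C@@H]1[C@]1(C)OC(C)(C)[C@@H](Br)C[C@@H]1OCOC | intermediate
26 | (1R,2S,4R,5R)-4-bromo-2-[(2S,3S,5S)-5-bromo-3-hydroxy-2,6,6-trimethyloxan-2-yl]-5-chloro-5-methylcyclohexyl acetate | CC(=O)O[C@@H]1C[C@@](C)(Cl)[C@H](Br)C[C@@H]1[C@]1(C)OC(C)(C)[C@@H](Br)C[C@@H]1O | target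

## Step count and risks

Total step count: 18.
Longest linear sequence: 12 steps (steps 2–6 and 12–18; the branches through step 1 and through steps 7–11 are equally long).

The three steps most likely to fail:

Step 12 (fragment union). The α-alkoxy organometallic may enolise the methyl ketone or add with poor facial control. The fallback sets out from ketone 10 and comes back at oxane 21, and it sets C3' later through the ring instead of through the reagent. 1,3-Dithiane is lithiated with n-BuLi and alkylated with prenyl bromide to give 2-(3-methylbut-2-en-1-yl)-1,3-dithiane F1. Its 2-lithio derivative adds to the chelated alkoxide of 10 to give dithianyl carbinol F2, and Ac2O/DMAP then gives its C1 acetate F3. MeI and CaCO3 in aqueous MeCN unmask the α-hydroxy ketone F4, and TBCO closes ring B to the oxan-3-one F5. LiBH(sBu)3 at −78 °C attacks the ring ketone from the equatorial side to give the axial C3' alcohol F6, and MOMCl/iPr2NEt returns 21.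

Step 14 (bromoetherification). The ring A alkene can compete for the bromonium ion and be trapped by the tertiary alcohol as a 2-oxabicyclo[2.2.2]octane. The fallback sets out from Weinreb amide 8 and comes back at 21, closing ring A after ring B. MeMgBr converts 8 into the open-chain hydroxy ketone F7. Union with 18 as in step 12 gives the open-chain diol F8, and acetylation gives the acetate F9. TBCO then meets only a 1,1-disubstituted and a monosubstituted alkene beside the prenyl group and gives the bromo-oxane diene F10. Metathesis with the second-generation Grubbs catalyst closes ring A to 21.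

Step 17 (bromonium-relayed chlorination). Chloride may open the bromonium ion at C4 irreversibly, or elimination may intervene.

## Further compounds

F1 | step 12 | 2-(3-methylbut-2-en-1-yl)-1,3-dithiane | CC(C)=CCC1SCCCS1
F2 | step 12 | (1R,6S)-6-{(1S)-1-hydroxy-1-[2-(3-methylbut-2-en-1-yl)-1,3-dithian-2-yl]ethyl}-3-methylcyclohex-3-en-1-ol | O[C@@H]1CC(C)=CC[C@@H]1[C@](C)(O)C1(CC=C(C)C)SCCCS1
F3 | step 12 | (1R,6S)-6-{(1S)-1-hydroxy-1-[2-(3-methylbut-2-en-1-yl)-1,3-dithian-2-yl]ethyl}-3-methylcyclohex-3-en-1-yl acetate | CC(=O)O[C@@H]1CC(C)=CC[C@@H]1[C@](C)(O)C1(CC=C(C)C)SCCCS1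
F4 | step 12 | (1R,6S)-6-[(2S)-2-hydroxy-6-methyl-3-oxohept-5-en-2-yl]-3-methylcyclohex-3-en-1-yl acetate | CC(=O)O[C@@H]1CC(C)=CC[C@@H]1[C@](C)(O)C(=O)CC=C(C)C
F5 | step 12 | (1R,6S)-6-[(2S,5S)-5-bromo-2,6,6-trimethyl-3-oxooxan-2-yl]-3-methylcyclohex-3-en-1-yl acetate | CC(=O)O[C@@H]1CC(C)=CC[C@@H]1[C@]1(C)OC(C)(C)[C@@H](Br)CC1=O
F6 | step 12 | (1R,6S)-6-[(2S,3S,5S)-5-bromo-3-hydroxy-2,6,6-trimethyloxan-2-yl]-3-methylcyclohex-3-en-1-yl acetate | CC(=O)O[C@@H]1CC(C)=CC[C@@H]1[C@]1(C)OC(C)(C)[C@@H](Br)C[C@@H]1O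
F7 | step 14 | (3S,4R)-4-hydroxy-6-methyl-3-(prop-2-en-1-yl)hept-6-en-2-one | C=C(C)C[C@@H](O)[C@H](CC=C)C(C)=O
F8 | step 14 | (4R,5S,6S,7S)-7-(methoxymethoxy)-2,6,10-trimethyl-5-(prop-2-en-1-yl)undeca-1,9-diene-4,6-diol | C=C(C)C[C@@H](O)[C@H](CC=C)[C@](C)(O)[C@@H](OCOC)CC=C(C)C
F9 | step 14 | (4R,5S,6S,7S)-6-hydroxy-7-(methoxymethoxy)-2,6,10-trimethyl-5-(prop-2-en-1-yl)undeca-1,9-dien-4-yl acetate | C=C(C)C[C@@H](OC(C)=O)[C@H](CC=C)[C@](C)(O)[C@@H](OCOC)CC=C(C)C
F10 | step 14 | (4R,5S)-5-[(2S,3S,5S)-5-bromo-3-(methoxymethoxy)-2,6,6-trimethyloxan-2-yl]-2-methylocta-1,7-dien-4-yl acetate | C=C(C)C[C@@H](OC(C)=O)[C@H](CC=C)[C@]1(C)OC(C)(C)[C@@H](Br)C[C@@H]1OCOC
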